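How much G stands in the north flask at 10 h, and which remedy adds most to it?

| setting | north | east | flask |
|---|---|---|---|
| Q | 0.40 M | 0.40 M | 0.40 M |
| X | 0.36 M | 0.36 M | 0.360 M |
| D | 2 M | 2 M | 2.00 M |
| temperature | 0 °C | 6 °C | 0 °C |
| remark | the very flask that is asked about, followed so far | run made earlier |  |
| time |  |  | 10 h |

| north: time / h | north: G / % | east: time / h | east: G / % |
|---|---|---|---|
| 1.50 | 43.1 | 1.50 | 33.7 |
| 3.00 | 44.4 | 3.00 | 33.0 |
| 5.00 | 40.9 | 5.00 | 30.3 |
| 6.00 | 38.4 | 6.00 | 28.4 |

(standard deviation of a reading: 1 percentage point)

- zeta: change nothing and wait 5.0 h more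
- alpha: at 10 h add X, 100 % of the amount charged, then wait 5.0 h
- eta: at 10 h raise the temperature by 25 K, then wait 5.0 h
- theta: at 10 h take out 90 % of the G then present, then wait 5.0 h

1. G, in percent of the Q first charged, at 10 h
2. the remedy with the largest gain of G, or "none" below 2 percentage points (zeta / alpha / eta / theta / none)
3. G present, with what was taken out counted in, in percent of the Q first charged, after eta
4. G present, with what was taken out counted in, in percent of the Q first charged, after theta

- removed G is counted in
- the numbers in the tables scatter with a standard deviation of 1 percentage point
- reactions considered so far: Q + X <-> G; D + X <-> E; D <-> J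
- additions bring no volume worth counting

We reckon in fractions of the charge. X, charged less than Q, is the limiting reagent, and Q and X stand in the ratio 1.11, so each part of the Q charge bound as G takes that many parts of the X charge. We read the north reading at 3.00 h, 44.4 %, as the balance of Q + X ⇌ G, and as an approximation we leave out of the count whatever X has gone to E by then. That leaves free X at 50.7 % of its charge and gives a holding ratio of 1.58: G over free Q times free X, each as a fraction of its own charge, the equilibrium quotient for this charge at 0 °C.

Two extremes follow. In the first, X stops leaving and G stays at that reading, 44.4 %. For the other extreme, the north reading at 6.00 h, 38.4 %, asks under the same ratio for free X of 39.6 %, so we reckon 17.8 % of the X charge gone to E in between, an estimate that carries the scatter of both readings. Kept at that steady pace up to 10 h, the loss reaches 41.5 %, and the holding ratio then returns 29.2 %.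

The north flask should lie between these, since the free X we reckon falls over those hours and a pace that goes with free X slows as it falls. We commit to the middle, 36.8 %.

The forecast, reading that “the fall accelerates”, gives 27 % at 10 h, 1.5 % after eta and 30.5 % after theta, and names alpha. Its G at 10 h stands lower than our steady-pace extreme.

The north flask gives 38.0 % at 10 h, 13.1 % after eta and 52.0 % after theta, and the best remedy is alpha, gaining 22 percentage points. E stands at 0.0804 M at 10.0 h, which is 22.3 % of the X charge, less than the steady pace gave. Put into the holding ratio, that loss returns 36.7 %.

    Q + X ⇌ G (K = 4.78 /M, k = 0.236 /M/min, Ea = 50.0 kJ/mol, ΔH = −49.0 kJ/mol)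
    D + X ⇌ E (K = 0.628 /M, k = 0.00110 /M/min, Ea = 76.0 kJ/mol, ΔH = −15.0 kJ/mol)
    D ⇌ J (K = 0.406, k = 0.0480 /min, Ea = 83.0 kJ/mol, ΔH = −30.0 kJ/mol)
    (constants at 0 °C)

For the neighbour charged with 0.22 M of X at the same temperature, the holding ratio scales with the X charge to 0.963, and with Q to X now 1.82 it gives 30.2 % before any loss to E is counted. The computed neighbour gives 25.7 %, with E at 0.0454 M.

(Readings and results were computed with made-up constants, noise included.)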